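**Retrosynthetic overview**

1. 34 ⇐ 33 ⇐ 32 ⇐ 29: the acetate, the free alcohol and the exocyclic methylene (Mannich/elimination) are placed last on the macrocyclic cis-fused γ-lactone 29.
2. 29 ⇐ 27: the 14-membered carbocycle is closed at C6–C7, the one C(sp3)–C(sp2) ring bond lying opposite the lactone. C6 is the CH2 two atoms from the C3=C4 alkene (before the event, the terminus of a C3=C4–C5=C6 diene); C7 is the vinylic CH of the C7=C8 alkene carrying CH2OAc (before the event, a Z-iodoalkene). Forward: diene hydroboration, then intramolecular B-alkyl Suzuki–Miyaura coupling.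
3. 27 ⇐ 21: the five-membered lactone ring (O, C2, C1, C15, C16) is formed first, from the syn-homoallylic alcohol 21 (vinyl to CH2–C=O by hydroboration/oxidation and oxidative lactonisation); the 14-membered ring is formed second.
4. 21 ⇐ allene 14 + enynal 18: one allene hydroboration/allylboration with a chiral borane joins the halves and sets C1 and C2.
5. 14 ⇐ propargyl alcohol 2 + bromide 1 (anti-carbomagnesiation/iodination fixes the Z-iodoalkene), then SeO2 oxidation, propargylation, Crabbé homologation; 18 ⇐ commercial enynol 15.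

Key step: step 13

Numbering used in the text: cembrane numbering; C1 and C2 are the ring-fusion carbons (C2 bears the lactone oxygen), C3=C4(CH3), C7=C8(CH2OAc), C11=C12(CH3), and C15/C16/C17 are the lactone α-carbon, carbonyl carbon and exocyclic methylene.

Assumption: the (10R)-borane of step 9 is taken to deliver the (Z)-allyl unit to the Re face of aldehyde 18 (giving the 5R,6S alcohol); if the sense of induction is the reverse, the (10S)-borane is used in the same way.

**Route**

Step 1
Reactants: 1 5-bromo-2-methylpent-2-ene; 2 prop-2-yn-1-ol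
Product: 5 (2Z)-3-iodo-2-(4-methylpent-3-en-1-yl)prop-2-en-1-ol, via (4-methylpent-3-en-1-yl)magnesium bromide 3 (not isolated), via alkenylmagnesium alkoxide chelate 4 (not isolated)
Conditions: Mg, THF, reflux (3, 2.5 equiv); 2, CuI (10 mol %), THF/Et2O, −20 °C to rt; then I2, −40 °C to rt; 1 M HCl work-up
Reagents that add atoms: iodine, II
Why: CuI-catalysed anti-carbomagnesiation of propargyl alcohol: the magnesium alkoxide directs trans addition of the alkyl group (to C2) and magnesium (to C3) into a five-membered chelate, and iodinolysis with retention puts iodine cis to CH2OH, which fixes the geometry of the later C7=C8 alkene.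

Step 2
Reactants: 5 (2Z)-3-iodo-2-(4-methylpent-3-en-1-yl)prop-2-en-1-ol
Product: 6 tert-butyl{[(2Z)-3-iodo-2-(4-methylpent-3-en-1-yl)prop-2-en-1-yl]oxy}dimethylsilane
Conditions: TBSCl, imidazole, CH2Cl2, 0 °C to rt
Reagents that add atoms: tert-butyl(chloro)dimethylsilane, CC(C)(C)[Si](C)(C)Cl
Why: Standard silyl ether formation protects the primary allylic alcohol through the organometallic, oxidative and basic steps that follow.

Step 3
Reactants: 6 tert-butyl{[(2Z)-3-iodo-2-(4-methylpent-3-en-1-yl)prop-2-en-1-yl]oxy}dimethylsilane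
Product: 7 (2E,6Z)-6-{[tert-butyl(dimethyl)silyl]oxymethyl}-7-iodo-2-methylhepta-2,6-dien-1-ol
Conditions: SeO2 (0.3 equiv), t-BuOOH, salicylic acid (cat.), CH2Cl2, 0 °C to rt; NaBH4/MeOH work-up at 0 °C to return any enal to 7
Reagents that add atoms: selenium dioxide, O=[Se]=O (catalytic oxygen carrier); tert-butyl hydroperoxide, CC(C)(C)OO (terminal oxidant)
Why: SeO2 allylic oxidation (ene reaction, then [2,3]-sigmatropic shift) should hydroxylate the E-methyl of the electron-rich isopropylidene group to give the E allylic alcohol, while the electron-poor iodoalkene is left alone.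

Step 4
Reactants: 7 (2E,6Z)-6-{[tert-butyl(dimethyl)silyl]oxymethyl}-7-iodo-2-methylhepta-2,6-dien-1-ol
Product: 8 (1Z,5E)-7-bromo-2-{[tert-butyl(dimethyl)silyl]oxymethyl}-1-iodo-6-methylhepta-1,5-diene
Conditions: CBr4, PPh3, CH2Cl2, −20 to 0 °C
Reagents that add atoms: carbon tetrabromide, BrC(Br)(Br)Br
Why: Appel bromination converts the primary allylic alcohol into the bromide by SN2 displacement of the oxyphosphonium group, without allylic transposition or loss of alkene geometry at low temperature.

Step 5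
Reactants: 8 (1Z,5E)-7-bromo-2-{[tert-butyl(dimethyl)silyl]oxymethyl}-1-iodo-6-methylhepta-1,5-diene; 9 1-(trimethylsilyl)propyne
Product: 12 (1Z,5E)-2-{[tert-butyl(dimethyl)silyl]oxymethyl}-1-iodo-6-methyldeca-1,5-dien-9-yne, via 3-lithio-1-(trimethylsilyl)propyne 10 (not isolated), via C-silylated enyne 11 (not isolated)
Conditions: 9 (1.3 equiv), n-BuLi (1.2 equiv), THF, −78 to −20 °C; 8, −78 to 0 °C; then MeOH, K2CO3, rt
Reagents that add atoms: none
Why: SN2 alkylation of the primary allylic bromide by the propargylic lithium reagent (reaction at its CH2 terminus) builds C13–C14, and methanolic K2CO3 then removes the alkynyl silyl group (protodesilylation); the stabilised carbanion should not exchange with the iodoalkene.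

Step 6
Reactants: 12 (1Z,5E)-2-{[tert-butyl(dimethyl)silyl]oxymethyl}-1-iodo-6-methyldeca-1,5-dien-9-yne
Product: 14 (1Z,5E)-2-{[tert-butyl(dimethyl)silyl]oxymethyl}-1-iodo-6-methylundeca-1,5,9,10-tetraene, via propargylic dicyclohexylamine 13 (not isolated)
Conditions: (CH2O)n, Cy2NH, CuI (0.5 equiv), dioxane, reflux
Reagents that add atoms: paraformaldehyde (formaldehyde), C=O
Why: Crabbé homologation: CuI-mediated Mannich coupling of the terminal alkyne with formaldehyde and the amine gives 13, which undergoes intramolecular hydride transfer with loss of the imine to give the monosubstituted allene.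

Step 7
Reactants: 15 (2E)-3-methylpent-2-en-4-yn-1-ol
Product: 17 (2E)-3-methyl-5-(trimethylsilyl)pent-2-en-4-yn-1-ol, via bis-silylated enynol 16 (not isolated)
Conditions: EtMgBr (2.2 equiv), THF, 0 to 40 °C; TMSCl (2.3 equiv), 0 °C to rt; then 1 M H2SO4, rt
Reagents that add atoms: chlorotrimethylsilane, C[Si](C)(C)Cl
Why: Double deprotonation (alkoxide and acetylide) and silylation, then selective acidic hydrolysis of the O–Si bond, caps the alkyne so that it is inert to boranes until step 10.

Step 8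
Reactants: 17 (2E)-3-methyl-5-(trimethylsilyl)pent-2-en-4-yn-1-ol
Product: 18 (2E)-3-methyl-5-(trimethylsilyl)pent-2-en-4-ynal
Conditions: MnO2 (activated, excess), CH2Cl2, rt
Reagents that add atoms: none
Why: MnO2 oxidation is selective for the allylic alcohol and should give the E enal without isomerisation.

Step 9
Reactants: 14 (1Z,5E)-2-{[tert-butyl(dimethyl)silyl]oxymethyl}-1-iodo-6-methylundeca-1,5,9,10-tetraene; 18 (2E)-3-methyl-5-(trimethylsilyl)pent-2-en-4-ynal
Product: 21 (3E,5R,6S,9E,13Z)-13-{[tert-butyl(dimethyl)silyl]oxymethyl}-6-ethenyl-14-iodo-3,9-dimethyl-1-(trimethylsilyl)tetradeca-3,9,13-trien-1-yn-5-ol, via (Z)-allylborane 19 (not isolated), via borinate ester 20 (not isolated)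
Conditions: (10R)-10-(trimethylsilyl)-9-borabicyclo[3.3.2]decane (1.2 equiv, freshly prepared solution), 14 (1.3 equiv), Et2O, −78 °C; then 18 (1.0 equiv), −78 °C; then 3 M NaOH, rt
Reagents that add atoms: none
Why: Allene hydroboration followed by aldehyde allylboration: the bulky chiral borane adds to the unsubstituted C=C of the allene to give, under kinetic control, the (Z)-γ-substituted allylborane 19, which reacts with 18 at −78 °C through a closed six-membered chair transition state, so that Z geometry becomes the syn (5R,6S) relationship while the silyl-bearing cage of the borane selects the aldehyde face.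

Step 10
Reactants: 21 (3E,5R,6S,9E,13Z)-13-{[tert-butyl(dimethyl)silyl]oxymethyl}-6-ethenyl-14-iodo-3,9-dimethyl-1-(trimethylsilyl)tetradeca-3,9,13-trien-1-yn-5-ol
Product: 24 (3S,4R,5E)-3-[(3E,7Z)-7-{[tert-butyl(dimethyl)silyl]oxymethyl}-8-iodo-3-methylocta-3,7-dien-1-yl]-6-methyloct-5-en-7-yne-1,4-diol, via bis(9-BBN) adduct 22 (not isolated), via silylalkyne diol 23 (not isolated)
Conditions: 9-BBN (2.5 equiv), THF, 0 °C to rt; then 3 M NaOH, 30% H2O2, MeOH, 0 °C to rt
Reagents that add atoms: hydrogen peroxide, OO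
Why: Hydroboration–oxidation: 9-BBN should add only to the monosubstituted vinyl group (boron at the terminus; one equivalent is consumed by the hydroxyl, and the silyl-capped enyne, trisubstituted alkenes and iodoalkene are far slower), alkaline H2O2 turns C–B into C–OH with no stereocentre touched, and the methanolic hydroxide also removes the alkynyl silyl group.

Step 11
Reactants: 24 (3S,4R,5E)-3-[(3E,7Z)-7-{[tert-butyl(dimethyl)silyl]oxymethyl}-8-iodo-3-methylocta-3,7-dien-1-yl]-6-methyloct-5-en-7-yne-1,4-diol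
Product: 26 (4S,5R)-4-[(3E,7Z)-7-{[tert-butyl(dimethyl)silyl]oxymethyl}-8-iodo-3-methylocta-3,7-dien-1-yl]-5-[(1E)-2-methylbut-1-en-3-yn-1-yl]oxolan-2-one, via lactol 25 (not isolated)
Conditions: TEMPO (0.2 equiv), PhI(OAc)2 (2.5 equiv), CH2Cl2, rt
Reagents that add atoms: none
Why: TEMPO/PhI(OAc)2 oxidative lactonisation: the oxoammonium species oxidises the primary alcohol selectively, the aldehyde is trapped by the C4 hydroxyl as lactol 25 and oxidised on to the γ-lactone, so the syn relationship from step 9 becomes the cis arrangement of the two chains on the lactone ring.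

Step 12
Reactants: 26 (4S,5R)-4-[(3E,7Z)-7-{[tert-butyl(dimethyl)silyl]oxymethyl}-8-iodo-3-methylocta-3,7-dien-1-yl]-5-[(1E)-2-methylbut-1-en-3-yn-1-yl]oxolan-2-one
Product: 27 (4S,5R)-4-[(3E,7Z)-7-{[tert-butyl(dimethyl)silyl]oxymethyl}-8-iodo-3-methylocta-3,7-dien-1-yl]-5-[(1E)-2-methylbuta-1,3-dien-1-yl]oxolan-2-one
Conditions: H2 (1 atm), Pd/CaCO3 poisoned with Pb(OAc)2 (Lindlar catalyst), quinoline, EtOAc, rt, stopped after one equivalent of H2
Reagents that add atoms: none
Why: Lindlar semihydrogenation should reduce the terminal conjugated alkyne to the vinyl group much faster than any alkene, giving the 3-methyl-1,3-diene with the trisubstituted alkenes and the iodoalkene unchanged.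

Step 13
Reactants: 27 (4S,5R)-4-[(3E,7Z)-7-{[tert-butyl(dimethyl)silyl]oxymethyl}-8-iodo-3-methylocta-3,7-dien-1-yl]-5-[(1E)-2-methylbuta-1,3-dien-1-yl]oxolan-2-one
Product: 29 (3aS,6E,10Z,14E,15aR)-10-{[tert-butyl(dimethyl)silyl]oxymethyl}-6,14-dimethyl-3a,4,5,8,9,12,13,15a-octahydrocyclotetradeca[b]furan-2(3H)-one, via B-alkyl-9-BBN adduct 28 (not isolated)
Conditions: 9-BBN (1.3 equiv), THF, 0 °C to rt; then added over 12 h to Pd(dppf)Cl2 (15 mol %), AsPh3 (30 mol %), Cs2CO3 (3 equiv), DMF/THF/H2O, 45 °C (final concentration about 1 mM); work-up at pH 3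
Reagents that add atoms: none
Why: 9-BBN adds across the terminal CH=CH2 of the 3-methyl-1,3-diene with boron on the terminal carbon to give the homoallylic borane 28; zerovalent palladium generated from Pd(dppf)Cl2 then inserts into the C–I bond of the Z-iodoalkene with retention, the base-activated B-alkyl group transmetalates and reductive elimination forms the C(sp3)–C(sp2) bond. The closest known reaction type is the B-alkyl Suzuki–Miyaura macrocyclisation of an iodoalkene tethered to a 9-BBN-hydroborated terminal alkene, and hydroboration of a diene terminus to a homoallylic borane is equally established. The one ring closed is the 14-membered carbocycle, formed by intramolecular cross-coupling of the two chain ends (an endo closure, both coupling carbons ending up in the ring), with the cis-substituted lactone from step 11 holding the two chains on the same face as a turn element. No stereocentre is created: the C7=C8 geometry is carried over from the iodoalkene of step 1 by the stereoretentive coupling, and C1 and C2 lie on the far side of the ring and are not touched. The step needs chemoselective hydroboration, secured because 27 has a single monosubstituted alkene while the others are trisubstituted or iodo-substituted and the lactone is inert to 9-BBN at rt, and it needs ring closure to beat oligomerisation and β-hydride elimination, secured by slow addition to about 1 mM and by the wide bite angle of dppf. Ionisation of the allylic lactone C–O bond is not expected to compete, because that alkene is trisubstituted and oxidative addition to the iodoalkene is far faster.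

Step 14
Reactants: 29 (3aS,6E,10Z,14E,15aR)-10-{[tert-butyl(dimethyl)silyl]oxymethyl}-6,14-dimethyl-3a,4,5,8,9,12,13,15a-octahydrocyclotetradeca[b]furan-2(3H)-one
Product: 32 (3aS,6E,10Z,14E,15aS)-10-{[tert-butyl(dimethyl)silyl]oxymethyl}-6,14-dimethyl-3-methylidene-3a,4,5,8,9,12,13,15a-octahydrocyclotetradeca[b]furan-2(3H)-one, via Mannich base 30 (not isolated), via trimethylammonium iodide 31 (not isolated)
Conditions: LiN(SiMe3)2, THF, −78 °C; dimethyl(methylidene)ammonium iodide, −78 °C to rt; then MeI, MeOH, rt; then NaHCO3 (aq), CH2Cl2, rt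
Reagents that add atoms: dimethyl(methylidene)ammonium iodide (Eschenmoser's salt), C=[N+](C)C.[I-]
Why: Mannich aminomethylation of the lactone enolate, then exhaustive methylation and Hofmann-type elimination, installs the exocyclic methylene; the α-centre formed in 30 is destroyed again, C3a and C15a are not enolisable, and the descriptor at C15a changes from R to S only because the new sp2 carbon changes the priorities.

Step 15
Reactants: 32 (3aS,6E,10Z,14E,15aS)-10-{[tert-butyl(dimethyl)silyl]oxymethyl}-6,14-dimethyl-3-methylidene-3a,4,5,8,9,12,13,15a-octahydrocyclotetradeca[b]furan-2(3H)-one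
Product: 33 (3aS,6E,10Z,14E,15aS)-10-(hydroxymethyl)-6,14-dimethyl-3-methylidene-3a,4,5,8,9,12,13,15a-octahydrocyclotetradeca[b]furan-2(3H)-one
Conditions: HF·pyridine, pyridine, THF, 0 °C to rt
Reagents that add atoms: none
Why: Fluoride-mediated desilylation; buffered HF·pyridine is chosen because it should not add to the α-methylene lactone or open it.

Step 16
Reactants: 33 (3aS,6E,10Z,14E,15aS)-10-(hydroxymethyl)-6,14-dimethyl-3-methylidene-3a,4,5,8,9,12,13,15a-octahydrocyclotetradeca[b]furan-2(3H)-one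
Product: 34 [(3aS,6E,10Z,14E,15aS)-6,14-dimethyl-3-methylidene-2-oxo-2,3,3a,4,5,8,9,12,13,15a-decahydrocyclotetradeca[b]furan-10-yl]methyl acetate (CNP0158848.2)
Conditions: Ac2O, pyridine, DMAP (cat.), CH2Cl2, 0 °C to rt
Reagents that add atoms: acetic anhydride, CC(=O)OC(C)=O
Why: DMAP-catalysed acetylation of the primary allylic alcohol leaves the lactone and the alkenes untouched and gives the target.

**Compound list**

1 | 5-bromo-2-methylpent-2-ene | CC(C)=CCCBr | starting material
2 | prop-2-yn-1-ol (propargyl alcohol) | C#CCO | starting material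
3 | (4-methylpent-3-en-1-yl)magnesium bromide | CC(C)=CCC[Mg]Br | intermediate (not isolated)
4 | alkenylmagnesium alkoxide from anti-carbomagnesiation (Mg on C3 cis to CH2O) | Br[Mg]/C=C(\CO[Mg]Br)CCC=C(C)C | intermediate (not isolated)
5 | (2Z)-3-iodo-2-(4-methylpent-3-en-1-yl)prop-2-en-1-ol | I/C=C(\CO)CCC=C(C)C | intermediate
6 | tert-butyl{[(2Z)-3-iodo-2-(4-methylpent-3-en-1-yl)prop-2-en-1-yl]oxy}dimethylsilane | I/C=C(\CO[Si](C)(C)C(C)(C)C)CCC=C(C)C | intermediate
7 | (2E,6Z)-6-{[tert-butyl(dimethyl)silyl]oxymethyl}-7-iodo-2-methylhepta-2,6-dien-1-ol | I/C=C(\CO[Si](C)(C)C(C)(C)C)CC/C=C(\C)CO | intermediate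
8 | (1Z,5E)-7-bromo-2-{[tert-butyl(dimethyl)silyl]oxymethyl}-1-iodo-6-methylhepta-1,5-diene | I/C=C(\CO[Si](C)(C)C(C)(C)C)CC/C=C(\C)CBr | intermediate
9 | 1-(trimethylsilyl)propyne | CC#C[Si](C)(C)C | starting material
10 | 3-lithio-1-(trimethylsilyl)propyne | [Li]CC#C[Si](C)(C)C | intermediate (not isolated)
11 | (1Z,5E)-2-{[tert-butyl(dimethyl)silyl]oxymethyl}-1-iodo-6-methyl-10-(trimethylsilyl)deca-1,5-dien-9-yne | I/C=C(\CO[Si](C)(C)C(C)(C)C)CC/C=C(\C)CCC#C[Si](C)(C)C | intermediate (not isolated)
12 | (1Z,5E)-2-{[tert-butyl(dimethyl)silyl]oxymethyl}-1-iodo-6-methyldeca-1,5-dien-9-yne | I/C=C(\CO[Si](C)(C)C(C)(C)C)CC/C=C(\C)CCC#C | intermediate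
13 | N,N-dicyclohexyl propargylic amine (Mannich base of 12) | I/C=C(\CO[Si](C)(C)C(C)(C)C)CC/C=C(\C)CCC#CCN(C1CCCCC1)C1CCCCC1 | intermediate (not isolated)
14 | (1Z,5E)-2-{[tert-butyl(dimethyl)silyl]oxymethyl}-1-iodo-6-methylundeca-1,5,9,10-tetraene | I/C=C(\CO[Si](C)(C)C(C)(C)C)CC/C=C(\C)CCC=C=C | intermediate
15 | (2E)-3-methylpent-2-en-4-yn-1-ol | OC/C=C(\C)C#C | starting material
16 | O,C-bis(trimethylsilyl) derivative of 15 | C[Si](C)(C)OC/C=C(\C)C#C[Si](C)(C)C | intermediate (not isolated)
17 | (2E)-3-methyl-5-(trimethylsilyl)pent-2-en-4-yn-1-ol | OC/C=C(\C)C#C[Si](C)(C)C | intermediate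
18 | (2E)-3-methyl-5-(trimethylsilyl)pent-2-en-4-ynal | O=C/C=C(\C)C#C[Si](C)(C)C | intermediate
19 | (Z)-γ-substituted allylborane from 14 (boron of the 10R cage on the CH2 terminus) | I/C=C(\CO[Si](C)(C)C(C)(C)C)CC/C=C(\C)CC/C=C\CB1[C@@H]2CCC[C@@H](CCC2)[C@@H]1[Si](C)(C)C | intermediate (not isolated)
20 | borinate ester of 21 with the 10R cage | O(B1[C@@H]2CCC[C@@H](CCC2)[C@@H]1[Si](C)(C)C)[C@H]([C@H](C=C)CC/C(C)=C/CC/C(CO[Si](C)(C)C(C)(C)C)=C/I)/C=C(\C)C#C[Si](C)(C)C | intermediate (not isolated)
21 | (3E,5R,6S,9E,13Z)-13-{[tert-butyl(dimethyl)silyl]oxymethyl}-6-ethenyl-14-iodo-3,9-dimethyl-1-(trimethylsilyl)tetradeca-3,9,13-trien-1-yn-5-ol | O[C@H]([C@H](C=C)CC/C(C)=C/CC/C(CO[Si](C)(C)C(C)(C)C)=C/I)/C=C(\C)C#C[Si](C)(C)C | intermediate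
22 | bis(9-BBN) adduct of 21 (B–O at the carbinol, B–C at the former vinyl terminus) | O(B1C2CCCC1CCC2)[C@H]([C@H](CCB1C2CCCC1CCC2)CC/C(C)=C/CC/C(CO[Si](C)(C)C(C)(C)C)=C/I)/C=C(\C)C#C[Si](C)(C)C | intermediate (not isolated)
23 | silylalkyne diol (8-trimethylsilyl derivative of 24) | O[C@H]([C@H](CCO)CC/C(C)=C/CC/C(CO[Si](C)(C)C(C)(C)C)=C/I)/C=C(\C)C#C[Si](C)(C)C | intermediate (not isolated)
24 | (3S,4R,5E)-3-[(3E,7Z)-7-{[tert-butyl(dimethyl)silyl]oxymethyl}-8-iodo-3-methylocta-3,7-dien-1-yl]-6-methyloct-5-en-7-yne-1,4-diol | O[C@H]([C@H](CCO)CC/C(C)=C/CC/C(CO[Si](C)(C)C(C)(C)C)=C/I)/C=C(\C)C#C | intermediate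
25 | lactol of 26 (oxolan-2-ol, both anomers) | OC1C[C@H](CC/C(C)=C/CC/C(CO[Si](C)(C)C(C)(C)C)=C/I)[C@H](/C=C(\C)C#C)O1 | intermediate (not isolated)
26 | (4S,5R)-4-[(3E,7Z)-7-{[tert-butyl(dimethyl)silyl]oxymethyl}-8-iodo-3-methylocta-3,7-dien-1-yl]-5-[(1E)-2-methylbut-1-en-3-yn-1-yl]oxolan-2-one | O=C1C[C@H](CC/C(C)=C/CC/C(CO[Si](C)(C)C(C)(C)C)=C/I)[C@H](/C=C(\C)C#C)O1 | intermediate
27 | (4S,5R)-4-[(3E,7Z)-7-{[tert-butyl(dimethyl)silyl]oxymethyl}-8-iodo-3-methylocta-3,7-dien-1-yl]-5-[(1E)-2-methylbuta-1,3-dien-1-yl]oxolan-2-one | O=C1C[C@H](CC/C(C)=C/CC/C(CO[Si](C)(C)C(C)(C)C)=C/I)[C@H](/C=C(\C)C=C)O1 | intermediate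
28 | B-alkyl-9-BBN adduct of 27 (boron on C6) | O=C1C[C@H](CC/C(C)=C/CC/C(CO[Si](C)(C)C(C)(C)C)=C/I)[C@H](/C=C(\C)CCB2C3CCCC2CCC3)O1 | intermediate (not isolated)
29 | (3aS,6E,10Z,14E,15aR)-10-{[tert-butyl(dimethyl)silyl]oxymethyl}-6,14-dimethyl-3a,4,5,8,9,12,13,15a-octahydrocyclotetradeca[b]furan-2(3H)-one | O=C1O[C@H]2/C=C(\C)CC/C=C(\CO[Si](C)(C)C(C)(C)C)CC/C=C(\C)CC[C@H]2C1 | intermediate
30 | 3-[(dimethylamino)methyl] derivative of 29 (Mannich base, both C3 epimers) | CN(C)CC1C(=O)O[C@H]2/C=C(\C)CC/C=C(\CO[Si](C)(C)C(C)(C)C)CC/C=C(\C)CC[C@@H]12 | intermediate (not isolated)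
31 | 3-[(trimethylammonio)methyl] iodide of 29 | C[N+](C)(C)CC1C(=O)O[C@H]2/C=C(\C)CC/C=C(\CO[Si](C)(C)C(C)(C)C)CC/C=C(\C)CC[C@@H]12.[I-] | intermediate (not isolated)
32 | (3aS,6E,10Z,14E,15aS)-10-{[tert-butyl(dimethyl)silyl]oxymethyl}-6,14-dimethyl-3-methylidene-3a,4,5,8,9,12,13,15a-octahydrocyclotetradeca[b]furan-2(3H)-one | C=C1C(=O)O[C@H]2/C=C(\C)CC/C=C(\CO[Si](C)(C)C(C)(C)C)CC/C=C(\C)CC[C@@H]12 | intermediate
33 | (3aS,6E,10Z,14E,15aS)-10-(hydroxymethyl)-6,14-dimethyl-3-methylidene-3a,4,5,8,9,12,13,15a-octahydrocyclotetradeca[b]furan-2(3H)-one | C=C1C(=O)O[C@H]2/C=C(\C)CC/C=C(\CO)CC/C=C(\C)CC[C@@H]12 | intermediate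
34 | [(3aS,6E,10Z,14E,15aS)-6,14-dimethyl-3-methylidene-2-oxo-2,3,3a,4,5,8,9,12,13,15a-decahydrocyclotetradeca[b]furan-10-yl]methyl acetate (CNP0158848.2) | C=C1C(=O)O[C@H]2/C=C(\C)CC/C=C(\COC(C)=O)CC/C=C(\C)CC[C@@H]12 | target

**Step count and risks**

Total step count: 16. Longest linear sequence: 14 steps (steps 1–6, then 9–16, from 1 and 2); the aldehyde branch (steps 7 and 8) is 2 steps.

Steps most likely to fail:

Step 13 (macrocyclisation). Oligomerisation, protodeboronation or β-hydride elimination of the alkylpalladium species may outrun ring closure, and ionisation of the allylic lactone C–O bond by zerovalent palladium may compete. The fallback sets out from 27 and returns at 29, closing the same bond by an intramolecular Negishi coupling. 27 is hydroborated to 28 as in step 13 and oxidised with NaBO3·4H2O to the primary alcohol F1. I2/PPh3/imidazole converts it into the primary alkyl iodide F2. Zn dust with LiCl in THF at 40 °C should insert into the C(sp3)–I bond only, giving the alkylzinc iodide F3, which is added slowly to Pd(PPh3)4 in THF/DMA at 50 °C to give 29.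

Step 9 (allylboration). Z-to-E isomerisation of allylborane 19 by 1,3-boratropic shift before the aldehyde reacts would erode the syn relationship, and facial discrimination of the enal may be insufficient. The fallback sets out from 14 and returns at 21; it separates the two control elements. 14 undergoes CuCl/NaOtBu/P(4-MeOC6H4)3-catalysed protoboration with B2pin2 and MeOH to give the configurationally stable (Z)-allylboronic pinacol ester F4. The chiral phosphoric acid TRIP (the enantiomer that gives Re-face attack) catalyses its addition to 18 in toluene at −30 °C (Z-boronate gives syn, the catalyst selects the face) to give the O-boryl adduct F5, which is hydrolysed on work-up to 21.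

Step 6 (Crabbé homologation). The copper acetylide formed on the way may couple with the iodoalkene at reflux, and the hot amine may degrade the allylic silyl ether region. The fallback sets out from 12 and returns at 14; it makes the allene without copper or heat. 12 is deprotonated with EtMgBr to the alkynylmagnesium bromide F6 and treated with paraformaldehyde to give the propargylic alcohol F7. Mitsunobu reaction with 2-nitrobenzenesulfonylhydrazide (PPh3, DEAD, THF, −15 °C) gives the propargylic sulfonylhydrazide F8, which on warming loses the sulfinic acid to the propargylic diazene F9. Retro-ene loss of N2 from that diazene gives 14.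

**Further compounds**

F1 | step 13 | (4S,5R)-5-[(1E)-4-hydroxy-2-methylbut-1-en-1-yl] analogue of 27 (primary alcohol at C6) | O=C1C[C@H](CC/C(C)=C/CC/C(CO[Si](C)(C)C(C)(C)C)=C/I)[C@H](/C=C(\C)CCO)O1
F2 | step 13 | (4S,5R)-5-[(1E)-4-iodo-2-methylbut-1-en-1-yl] analogue of 27 (primary iodide at C6) | O=C1C[C@H](CC/C(C)=C/CC/C(CO[Si](C)(C)C(C)(C)C)=C/I)[C@H](/C=C(\C)CCI)O1
F3 | step 13 | alkylzinc iodide from F2 (zinc on C6) | O=C1C[C@H](CC/C(C)=C/CC/C(CO[Si](C)(C)C(C)(C)C)=C/I)[C@H](/C=C(\C)CC[Zn]I)O1
F4 | step 9 | (Z)-allylboronic pinacol ester from 14 | I/C=C(\CO[Si](C)(C)C(C)(C)C)CC/C=C(\C)CC/C=C\CB1OC(C)(C)C(C)(C)O1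
F5 | step 9 | O-(pinacolatoboryl) derivative of 21 | O(B1OC(C)(C)C(C)(C)O1)[C@H]([C@H](C=C)CC/C(C)=C/CC/C(CO[Si](C)(C)C(C)(C)C)=C/I)/C=C(\C)C#C[Si](C)(C)C
F6 | step 6 | alkynylmagnesium bromide from 12 | I/C=C(\CO[Si](C)(C)C(C)(C)C)CC/C=C(\C)CCC#C[Mg]Br
F7 | step 6 | (6E,10Z)-10-{[tert-butyl(dimethyl)silyl]oxymethyl}-11-iodo-6-methylundeca-6,10-dien-2-yn-1-ol | I/C=C(\CO[Si](C)(C)C(C)(C)C)CC/C=C(\C)CCC#CCO
F8 | step 6 | N-propargyl-N-(2-nitrobenzenesulfonyl)hydrazine from F7 | I/C=C(\CO[Si](C)(C)C(C)(C)C)CC/C=C(\C)CCC#CCN(N)S(=O)(=O)c1ccccc1[N+](=O)[O-]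
F9 | step 6 | propargylic monoalkyl diazene from F8 | I/C=C(\CO[Si](C)(C)C(C)(C)C)CC/C=C(\C)CCC#CCN=N
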